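Amounts speak most plainly in these runs: the charge of second nucleophile as a fraction of the charge of starting material, 60.0 % in the new flask, is the capture ceiling, the most other capture product that one-to-one use of second nucleophile allows, which marks second nucleophile as the limiting reagent for that product.

the same everywhere: starting material 0.50 M; first nucleophile 1.25 M
- Thursday's: second nucleophile 0.30 M; protic impurity 0.013 M; run made earlier
- Wednesday's: second nucleophile 0.30 M; protic impurity 0.019 M; run made earlier
- Saturday's: second nucleophile 0.45 M; protic impurity 0.025 M; run made earlier
- flask: second nucleophile 0.300 M; protic impurity 0.0250 M; time 8.0 min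

- Thursday's (time / min: other capture product / %, target / %): 0.667: 24.8, 18.9; 1.00: 36.8, 20.6; 1.33: 42.4, 22.5; 2.50: 56.1, 22.2; 3.00: 58.3, 20.4; 5.00: 59.3, 22.2; 8.00: 62.1, 18.6
- Wednesday's (time / min: other capture product / %, target / %): 1.00: 35.2, 21.0; 2.50: 53.8, 20.5; 3.00: 57.3, 19.7; 5.00: 61.7, 19.1; 6.00: 62.1, 18.3; 8.00: 59.3, 18.5
- Saturday's (time / min: other capture product / %, target / %): 1.50: 60.0, 15.3; 3.00: 75.5, 8.9; 5.00: 84.0, 7.6; 6.00: 85.1, 4.9; 8.00: 85.4, 6.4

(scatter of a reading: 1 percentage point)

- share of other capture product in other capture product plus target at 6.0 s
- share of other capture product in other capture product plus target at 50 s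
- share of other capture product in other capture product plus target at 8.0 min
- which of other capture product and target there is more of at 8.0 min



Second nucleophile is the first setting. By hand, going from Thursday's charge to Saturday's lifts the ceiling from 60.0 % to 90.0 %, and in the runs other capture product at 8.0 min averages 60.7 % over Thursday's and Wednesday's runs and reads 85.4 % in Saturday's run.

Protic impurity is the second. By hand, if each molecule took one molecule of starting material, the new flask would lose 5.00 % of its starting material and keep 95.0 %, more than its ceiling. In the runs, going from Thursday's impurity to Wednesday's moves other capture product from 59.3 % to 61.7 % at 5.00 min, but from 62.1 % to 59.3 % at 8.00 min, so these two late pairs show no steady direction.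

Time is the third. By hand, the count stops at the ceiling, and those same readings lie on both sides of 60.0 % from 5.00 min to 8.00 min. Target at 8.0 min in Thursday's and Wednesday's runs averages 18.6 %, which gives this reckoning of my own for the new flask:

share at the latest time = ceiling / (ceiling + target) = 60.0 % / (60.0 % + 18.6 %) = 76.4 %

Thursday's shares on either side of 50 s average 60.4 %, and the runs hold no reading before 0.667 min, so I give no number for 6.0 s.

The forecast gives 25 % at 6.0 s, within 5 % to 45 %, then 59 % at 50 s and 76 % at 8.0 min, with other capture product ahead, and says of the early time that “target should lead, though this is very uncertain”.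

The new flask gives 41.4 % at 6.0 s, 16 percentage points above the forecast, then 59.8 % at 50 s and 76.6 % at 8.0 min, with other capture product ahead.

    starting material → intermediate (k = 1.60 min⁻¹)
    first nucleophile + intermediate ⇌ target (K = 0.920 M⁻¹, k = 3.90 M⁻¹ min⁻¹)
    starting material + protic impurity → quenched substrate (k = 4.10 M⁻¹ min⁻¹)
    starting material + target → side product (k = 0.120 M⁻¹ min⁻¹)
    second nucleophile + intermediate → other capture product (k = 10.0 M⁻¹ min⁻¹)

Against the ceiling of 60.0 %, the new flask ends with 60.0 % of other capture product and 0.072 % of its second nucleophile's charge left. The neighbouring flask with 1.2 M of starting material has a ceiling of 25.0 % and ends with 25.0 % of other capture product.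

(The data are simulated for an exercise, noise included.)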